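C1 = ring C=O, C2=C3 = enone CH=CH, C4 and C5 = CHOH, C6 = C(OH) bearing the (Z)-heptadec-8-enyl chain; the target is (4S,5R,6R). Endgame: C2–C3 dehydrogenation, which can only go one way because C6 is quaternary, then acid removal of a C4/C5 acetonide and a C6 silyl ether.
Enabling feature: the tertiary α-ketol C1(=O)–C6(OH)(alkyl) inside the six-membered ring. Its carbonyl carbon C1 carries only the two ring bonds and is joined through the unsubstituted C2–C3 unit to the trans-C4/C5 diol. C1–C6 is therefore a crossed-benzoin bond, C1 can be carbon monoxide, and C2–C3 can be a vinyl group.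
Key disconnection (C1–C2 and C1–C6 in one operation): tandem Rh hydroformylation/NHC benzoin, a formal [5+1] annulation of keto olefin 12 with CO and H2 that also sets C6.
12 comes from Weinreb amide 5 (C3–C6 and both carbinol centres from L-tartrate acetonide 1) and the Grignard reagent of (Z)-bromide 10 (dec-1-yne + 1,7-dibromoheptane, then Lindlar).
Ring order: the temporary 1,3-dioxolane is bought with 1. The cyclohexane ring is the only ring of the skeleton and is closed last, in step 8. The dioxolane is removed in step 11.

Key step: step 8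

Step 1
Reactants: 1 dimethyl (4R,5R)-2,2-dimethyl-1,3-dioxolane-4,5-dicarboxylate (dimethyl 2,3-O-isopropylidene-L-tartrate)
Product: 2 methyl (4R,5S)-5-(hydroxymethyl)-2,2-dimethyl-1,3-dioxolane-4-carboxylate
Conditions: NaBH4 (0.6 equiv), MeOH, 0 °C
Reagents that add atoms: none
Why: Borohydride reduction of an α-alkoxy-activated ester should stop largely at the hydroxy ester when hydride is limiting, the C2 symmetry of 1 makes both esters equivalent so that only one mono-reduction product can form, and no stereocentre is touched.

Step 2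
Reactants: 2 methyl (4R,5S)-5-(hydroxymethyl)-2,2-dimethyl-1,3-dioxolane-4-carboxylate
Product: 3 methyl (4R,5R)-5-formyl-2,2-dimethyl-1,3-dioxolane-4-carboxylate
Conditions: Dess–Martin periodinane, CH2Cl2, 0 °C to rt
Reagents that add atoms: none
Why: Dess–Martin oxidation converts the primary alcohol into the aldehyde under neutral, non-epimerising conditions and leaves ester and acetonide untouched.

Step 3
Reactants: 3 methyl (4R,5R)-5-formyl-2,2-dimethyl-1,3-dioxolane-4-carboxylate
Product: 4 methyl (4R,5S)-2,2-dimethyl-5-vinyl-1,3-dioxolane-4-carboxylate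
Conditions: Ph3PCH3Br, KHMDS, THF, −78 °C to 0 °C
Reagents that add atoms: methyltriphenylphosphonium bromide, C[P+](c1ccccc1)(c1ccccc1)c1ccccc1.[Br-]
Why: Wittig methylenation with the non-stabilised ylide is much faster at the aldehyde than at the ester, and the low temperature together with the thermodynamic preference for the trans-dioxolane should preserve both stereocentres.

Step 4
Reactants: 4 methyl (4R,5S)-2,2-dimethyl-5-vinyl-1,3-dioxolane-4-carboxylate
Product: 5 (4R,5S)-N-methoxy-N,2,2-trimethyl-5-vinyl-1,3-dioxolane-4-carboxamide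
Conditions: MeNH(OMe)·HCl, i-PrMgCl, THF, −20 °C; then H2O
Reagents that add atoms: N,O-dimethylhydroxylamine hydrochloride, CNOC.Cl
Why: Weinreb amidation of the ester with the magnesium amide made in situ proceeds at low temperature without enolisation of the α-alkoxy centre and prepares a clean single addition in step 7.

Step 5
Reactants: 6 dec-1-yne; 7 1,7-dibromoheptane
Product: 9 1-bromoheptadec-8-yne, via dec-1-ynyllithium 8 (not isolated)
Conditions: 6, n-BuLi, THF, −78 °C; then 7 (3 equiv), DMPU, −78 °C to rt
Reagents that add atoms: n-butyllithium, [Li]CCCC (its lithium stays only in intermediate 8)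
Why: SN2 alkylation of a lithium acetylide with a primary bromide in a dipolar cosolvent is standard, and the excess of the symmetric dibromide 7 should hold back double alkylation.

Step 6
Reactants: 9 1-bromoheptadec-8-yne
Product: 10 (Z)-1-bromoheptadec-8-ene
Conditions: H2 (1 atm), Lindlar catalyst, quinoline, hexane, rt
Reagents that add atoms: none
Why: Lindlar semihydrogenation delivers H2 syn to the alkyne and thereby sets the (Z)-olefin of the side chain, while the primary bromide is inert.

Step 7
Reactants: 10 (Z)-1-bromoheptadec-8-ene; 5 (4R,5S)-N-methoxy-N,2,2-trimethyl-5-vinyl-1,3-dioxolane-4-carboxamide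
Product: 12 (Z)-1-[(4R,5S)-2,2-dimethyl-5-vinyl-1,3-dioxolan-4-yl]octadec-9-en-1-one, via (Z)-heptadec-8-enylmagnesium bromide 11 (not isolated)
Conditions: 10, Mg, THF, 40 °C; then 5, THF, 0 °C; then H2O
Reagents that add atoms: magnesium, [Mg] (stays only in intermediate 11)
Why: Grignard addition to the Weinreb amide stops at the chelated tetrahedral intermediate, which collapses to the ketone only on work-up, so that no tertiary alcohol forms and the α-centre is not epimerised.

Step 8
Reactants: 12 (Z)-1-[(4R,5S)-2,2-dimethyl-5-vinyl-1,3-dioxolan-4-yl]octadec-9-en-1-one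
Product: 14 (3aR,4R,7aS)-4-[(Z)-heptadec-8-enyl]-4-hydroxy-2,2-dimethylhexahydro-1,3-benzodioxol-5-one (C4/C5 acetonide of 2,3-dihydropleiogenone A), via keto aldehyde 13 (not isolated)
Conditions: Rh(acac)(CO)2 (1 mol %), Xantphos (2 mol %), CO/H2 (1:1, 10 bar), 2-(pentafluorophenyl)-6,7-dihydro-5H-pyrrolo[2,1-c][1,2,4]triazol-2-ium tetrafluoroborate (10 mol %), Et3N (20 mol %), toluene, 60 °C
Reagents that add atoms: carbon monoxide, [C-]#[O+]
Why: Proposed new method: the rhodium hydride adds to the only terminal alkene of 12, CO inserts and hydrogenolysis releases the linear keto aldehyde 13, which the triazolylidene turns at once into its Breslow enaminol, whose nucleophilic carbon C1 (the former CO) adds to the C6 ketone and, after proton transfer and loss of the carbene, leaves the C1(=O)–C6(OH) ketol, so that two C–C bonds, the ring, the ketone and the quaternary carbinol should arise from 12, CO and H2 without any by-product. The closest known reaction types are the orthogonal tandem hydroformylation/acyloin reaction of 1-alkenes (rhodium plus azolium salt under syngas, known as an intermolecular homocoupling) and the NHC-catalysed intramolecular crossed aldehyde–ketone benzoin reaction that gives six-membered tertiary acyloins, and only their merger in one flask is new. The cyclohexanone ring closes in the 6-exo-trig mode through a chair-like transition state that is trans-fused to the dioxolane. C6 is the only new stereocentre and is controlled by C5, because C1 has to approach anti to the equatorial C5–O bond (polar Felkin–Anh arrangement) while the C17 chain takes the pseudo-equatorial and the carbonyl oxygen the pseudo-axial position, which places C6–OH cis to C5–O and corresponds to 6R. The step needs terminal-over-internal alkene chemoselectivity and linear regioselectivity, which the monosubstituted vinyl group on a branched carbon and the wide-bite-angle, poorly isomerising Xantphos catalyst secure, and it needs benzoin addition to outrun aldol addition, which the trans-dioxolane secures because each conceivable five-ring aldol would have to form a trans-bicyclo[3.3.0]octane. As 13 is consumed as it forms, homo-benzoin and self-aldol reactions should stay negligible, and the weak amine base should leave C5, whose trans arrangement is the thermodynamic one in any case, untouched.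

Step 9
Reactants: 14 (3aR,4R,7aS)-4-[(Z)-heptadec-8-enyl]-4-hydroxy-2,2-dimethylhexahydro-1,3-benzodioxol-5-one
Product: 15 (3aR,4R,7aS)-4-[(Z)-heptadec-8-enyl]-2,2-dimethyl-4,5-bis(trimethylsilyloxy)-3a,4,7,7a-tetrahydro-1,3-benzodioxole
Conditions: TMSOTf, Et3N, CH2Cl2, 0 °C
Reagents that add atoms: trimethylsilyl trifluoromethanesulfonate, C[Si](C)(C)OS(=O)(=O)C(F)(F)F
Why: Soft enolisation with TMSOTf/Et3N can only occur toward C2 because C6 is quaternary, so a single silyl enol ether should form while the tertiary alcohol is capped as its TMS ether in the same operation.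

Step 10
Reactants: 15 (3aR,4R,7aS)-4-[(Z)-heptadec-8-enyl]-2,2-dimethyl-4,5-bis(trimethylsilyloxy)-3a,4,7,7a-tetrahydro-1,3-benzodioxole
Product: 16 (3aR,4R,7aS)-4-[(Z)-heptadec-8-enyl]-2,2-dimethyl-4-(trimethylsilyloxy)-3a,7a-dihydro-1,3-benzodioxol-5(4H)-one
Conditions: Pd(OAc)2 (1.1 equiv), MeCN, rt
Reagents that add atoms: none
Why: In the Saegusa–Ito oxidation, palladation of the silyl enol ether at C2 and β-hydride elimination from C3 install the C2=C3 double bond without base, so that the γ-alkoxy enone cannot eliminate and no stereocentre is affected.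

Step 11
Reactants: 16 (3aR,4R,7aS)-4-[(Z)-heptadec-8-enyl]-2,2-dimethyl-4-(trimethylsilyloxy)-3a,7a-dihydro-1,3-benzodioxol-5(4H)-one
Product: 17 pleiogenone A, (4S,5R,6R)-6-[(Z)-heptadec-8-enyl]-4,5,6-trihydroxycyclohex-2-en-1-one
Conditions: TFA/H2O, CH2Cl2, 0 °C to rt
Reagents that add atoms: none
Why: Acid hydrolysis cleaves the strained trans-fused acetonide and the tertiary TMS ether in one operation under conditions that should touch neither the enone, the (Z)-olefin nor any stereocentre.

Compound list
1 | dimethyl (4R,5R)-2,2-dimethyl-1,3-dioxolane-4,5-dicarboxylate | COC(=O)[C@@H]1OC(C)(C)O[C@H]1C(=O)OC | starting material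
2 | methyl (4R,5S)-5-(hydroxymethyl)-2,2-dimethyl-1,3-dioxolane-4-carboxylate | COC(=O)[C@@H]1OC(C)(C)O[C@H]1CO | intermediate
3 | methyl (4R,5R)-5-formyl-2,2-dimethyl-1,3-dioxolane-4-carboxylate | COC(=O)[C@@H]1OC(C)(C)O[C@H]1C=O | intermediate
4 | methyl (4R,5S)-2,2-dimethyl-5-vinyl-1,3-dioxolane-4-carboxylate | COC(=O)[C@@H]1OC(C)(C)O[C@H]1C=C | intermediate
5 | (4R,5S)-N-methoxy-N,2,2-trimethyl-5-vinyl-1,3-dioxolane-4-carboxamide | CON(C)C(=O)[C@@H]1OC(C)(C)O[C@H]1C=C | intermediate
6 | dec-1-yne | C#CCCCCCCCC | starting material
7 | 1,7-dibromoheptane | BrCCCCCCCBr | starting material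
8 | dec-1-ynyllithium | [Li]C#CCCCCCCCC | intermediate
9 | 1-bromoheptadec-8-yne | CCCCCCCCC#CCCCCCCCBr | intermediate
10 | (Z)-1-bromoheptadec-8-ene | CCCCCCCC/C=C\CCCCCCCBr | intermediate
11 | (Z)-heptadec-8-enylmagnesium bromide | CCCCCCCC/C=C\CCCCCCC[Mg]Br | intermediate
12 | (Z)-1-[(4R,5S)-2,2-dimethyl-5-vinyl-1,3-dioxolan-4-yl]octadec-9-en-1-one | CCCCCCCC/C=C\CCCCCCCC(=O)[C@@H]1OC(C)(C)O[C@H]1C=C | intermediate
13 | 3-[(4S,5R)-2,2-dimethyl-5-[(Z)-octadec-9-enoyl]-1,3-dioxolan-4-yl]propanal | CCCCCCCC/C=C\CCCCCCCC(=O)[C@@H]1OC(C)(C)O[C@H]1CCC=O | intermediate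
14 | (3aR,4R,7aS)-4-[(Z)-heptadec-8-enyl]-4-hydroxy-2,2-dimethylhexahydro-1,3-benzodioxol-5-one | CCCCCCCC/C=C\CCCCCCC[C@]1(O)C(=O)CC[C@@H]2OC(C)(C)O[C@@H]12 | intermediate
15 | (3aR,4R,7aS)-4-[(Z)-heptadec-8-enyl]-2,2-dimethyl-4,5-bis(trimethylsilyloxy)-3a,4,7,7a-tetrahydro-1,3-benzodioxole | CCCCCCCC/C=C\CCCCCCC[C@]1(O[Si](C)(C)C)C(O[Si](C)(C)C)=CC[C@@H]2OC(C)(C)O[C@@H]12 | intermediate
16 | (3aR,4R,7aS)-4-[(Z)-heptadec-8-enyl]-2,2-dimethyl-4-(trimethylsilyloxy)-3a,7a-dihydro-1,3-benzodioxol-5(4H)-one | CCCCCCCC/C=C\CCCCCCC[C@]1(O[Si](C)(C)C)C(=O)C=C[C@@H]2OC(C)(C)O[C@@H]12 | intermediate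
17 | pleiogenone A, (4S,5R,6R)-6-[(Z)-heptadec-8-enyl]-4,5,6-trihydroxycyclohex-2-en-1-one | CCCCCCCC/C=C\CCCCCCC[C@]1(O)C(=O)C=C[C@H](O)[C@H]1O | target

Total step count: 11
Longest linear sequence: 9 steps (steps 1–4 and 7–11, from 1)

Steps most likely to fail

Step 8 (tandem hydroformylation/benzoin).
- **What may go wrong:** binding of the free carbene to rhodium could slow the hydroformylation or erode its linear selectivity. The rhodium hydride could isomerise the chain olefin from Z to E. The facial selectivity of the addition to the ketone could be insufficient.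
- **Fallback:** known chemistry in which the ring is closed at C2=C3 instead of C1–C6. It sets out from 12. 1-Lithio-1-methoxyallene (methoxyallene, n-BuLi, THF, −78 °C), an acryloyl anion equivalent, should add to the ketone under polar Felkin–Anh control to give allenyl carbinol F1. Dilute aqueous H2SO4 in THF at 0 °C should hydrolyse the enol ether to hydroxy dienone F2. Ring-closing metathesis of the two terminal vinyl groups (Hoveyda–Grubbs II catalyst, dilute CH2Cl2, 40 °C) should give enone acetonide F3. Aqueous TFA as in step 11 brings the sequence back to the route at 17, so steps 9 and 10 are bypassed.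

Step 10 (Saegusa–Ito oxidation).
- **What may go wrong:** palladium(II) could engage the chain olefin (Z/E isomerisation or allylic oxidation). Protodesilylation of the enol ether by the acetic acid formed could also compete with palladation.
- **Fallback:** metal-free selenoxide elimination. It sets out from 15. PhSeCl in CH2Cl2 at −78 °C should selenenylate the silyl enol ether at C2 to give α-phenylselanyl ketone F4 (epimers at C2, both productive). H2O2/pyridine in CH2Cl2 at 0 °C should trigger selenoxide syn-elimination toward C3. The sequence comes back to the route at 16.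

Step 1 (mono-reduction).
- **What may go wrong:** over-reduction of the second ester and a merely statistical distribution between unreacted, mono-reduced and doubly reduced material.
- **Fallback:** differentiation by hydrolysis instead of by limiting hydride. It sets out from 1. One equivalent of KOH in MeOH should give half ester F5, which is separable by acid/base extraction. BH3·SMe2 in THF at 0 °C should then reduce the carboxylic acid chemoselectively beside the ester. The sequence comes back to the route at 2.

Further compounds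
F1 | step 8 | (4R,12Z)-4-[(4R,5S)-2,2-dimethyl-5-vinyl-1,3-dioxolan-4-yl]-3-methoxyhenicosa-1,2,12-trien-4-ol (allenyl carbinol) | CCCCCCCC/C=C\CCCCCCC[C@](O)(C(OC)=C=C)[C@@H]1OC(C)(C)O[C@H]1C=C
F2 | step 8 | (4R,12Z)-4-[(4R,5S)-2,2-dimethyl-5-vinyl-1,3-dioxolan-4-yl]-4-hydroxyhenicosa-1,12-dien-3-one (hydroxy dienone) | CCCCCCCC/C=C\CCCCCCC[C@](O)(C(=O)C=C)[C@@H]1OC(C)(C)O[C@H]1C=C
F3 | step 8 | (3aR,4R,7aS)-4-[(Z)-heptadec-8-enyl]-4-hydroxy-2,2-dimethyl-3a,7a-dihydro-1,3-benzodioxol-5(4H)-one (enone acetonide) | CCCCCCCC/C=C\CCCCCCC[C@]1(O)C(=O)C=C[C@@H]2OC(C)(C)O[C@@H]12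
F4 | step 10 | (3aR,4R,7aS)-4-[(Z)-heptadec-8-enyl]-2,2-dimethyl-6-(phenylselanyl)-4-(trimethylsilyloxy)hexahydro-1,3-benzodioxol-5-one (α-phenylselanyl ketone, epimers at the selenium-bearing carbon) | CCCCCCCC/C=C\CCCCCCC[C@]1(O[Si](C)(C)C)C(=O)C([Se]c3ccccc3)C[C@@H]2OC(C)(C)O[C@@H]12
F5 | step 1 | (4R,5R)-5-(methoxycarbonyl)-2,2-dimethyl-1,3-dioxolane-4-carboxylic acid (half ester) | COC(=O)[C@@H]1OC(C)(C)O[C@H]1C(=O)O
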